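## The problem

Tauranin (23) is a drimane meroterpenoid. Ring A (C1–C5 and C10, gem-dimethyl on C4) and ring B (C5–C10, angular methyl on C10, exocyclic methylene on C8) form a trans-decalin. C9 carries, through the methylene C11, a 3-hydroxy-5-(hydroxymethyl)-1,4-benzoquinone (ring carbons C1'–C6', C1' bonded to C11). The terpene and quinone halves meet at C9, a neopentyl position beside the quaternary C10, so the C9–C11 bond is hard to make once the decalin is complete. There are three contiguous stereocentres. C10 is quaternary and cannot be corrected, so it must be set absolutely. C9 (α to C8) and C5 (γ to C8 across C6–C7) can be equilibrated as long as C8 is a carbonyl carbon, and the natural arrangement (trans ring fusion, equatorial C11) is expected to be the stable one. The exocyclic alkene lies next to a nucleophilic quinone hydroxyl and isomerises or cyclises onto it under acid. The hydroxyquinone is a vinylogous acid that does not tolerate organometallic reagents or hydrogenation, and its hydroxymethyl group is prone to base-induced redox tautomerisation. Both groups must therefore appear late and under near-neutral conditions. The enabling feature is that ring B with a carbonyl at C8 is 3-methylcyclohexenone: the β carbon is C10 with its methyl group and the α carbon is C9. The bonds C1–C10 and C9–C11 can thus be formed in one conjugate addition with enolate alkylation, with C10 set by a chiral copper catalyst.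

## Retrosynthesis

**Quinone from an arene (23 ⇐ 22 ⇐ 21 ⇐ 20 ⇐ 19).** Only heteroatom bonds are cut: O–Si of the hydroxymethyl group, O–CH3 of the vinylogous ester 21, the quinone oxygen at C3' (phenol 20), and one O–CH3 of the dimethoxyarene 19. A 2,6-dimethoxyaryl group survives Grignard reagents, Lewis acid, hydrogenation and ylide; a quinone would not. The silyl group is removed last so that the hydroxymethyl group is never free while base acts on the quinone. The forward steps must avoid acid throughout.

**Exocyclic alkene (19 ⇐ 18).** The C8=C12 bond is cut by Wittig methylenation. A carbonyl at C8 turns ring B into a cyclohexanone, which makes C9 correctable. The forward step must methylenate a hindered ketone.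

**Ring-fusion configuration (18 ⇐ 17 ⇐ 16).** No skeletal bond is cut. The C6–C7 alkene is reintroduced and C5 is recognised as the γ position of an enone, so the cis-fused enone 16 can be epimerised to the trans-fused 17. This is preferred to insisting on a trans-selective ring closure, which the geometry of the cyclisation does not favour.

**Ring A (16 ⇐ 15 ⇐ 14).** The C4–C5 bond is cut. C4 becomes a tertiary cation masked as a methyl ether and C5 the γ carbon of a silyl dienol ether. Cutting C1–C10 instead would require the quaternary centre to be made in a ring closure, which is less controllable. The precursor 14 is monocyclic with two stereocentres. The forward reaction must attack through C5 and not C7.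

**Unsaturation (14 ⇐ 12).** The C6–C7 double bond is removed, giving the saturated ketone 12. Forward, the enolate must form toward C7 and away from the substituted C9.

**Key disconnection (12 ⇐ 10 + 3 + 9).** C1–C10 and C9–C11 are cut together. Cutting only C9–C11 would lead to an enantiopure trimethyldecalone that has no simple source. Cutting C10–CH3 would require a cyclohexenone already carrying the chain. The three precursors are an achiral commercial enone (10), a Grignard reagent (3) and a benzylic bromide (9). The forward step must set C10 by catalyst and alkylate a hindered magnesium enolate.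

**Fragments (3 ⇐ 2 ⇐ 1; 9 ⇐ 8 ⇐ 5 ⇐ 4).** The C–Mg bond and the tertiary C–O bond of 3 lead to bromide 2 and the commercial bromoalkene 1. In 9, the C11–Br bond leads to alcohol 8, and the C1'–C11 bond is cut by directed metalation and formylation of silyl ether 5 (through aryllithium 6 and aldehyde 7), made from commercial 3,5-dimethoxybenzyl alcohol 4.

## Roads not taken

**Alternative 1:** The cut is again C9–C11, but on a preformed decalin, and the angular methyl is traced to a cyclopropane. Et2Zn/CH2I2 (Simmons–Smith reaction) would cyclopropanate the C9–C10 alkene of the bicyclic allylic alcohol A2 on the face of its C8 hydroxyl, giving carbinol A1. Oxidation to the cyclopropyl ketone A3 and cleavage of the C9–C15 bond by Li/NH3 would unveil the C10 methyl group and leave negative charge at C9, to be alkylated in the same flask with 9, arriving at 18.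
- Merits: the trans relation of the C10 methyl and H5 is fixed by a directed, irreversible step, which is more secure than the equilibration in the chosen plan. The C9 enolate is regiospecific.
- Weak points: A2 is a chiral bicyclic alcohol with two stereocentres and no short enantioselective source. The reductive opening must cleave C9–C15 and not the ring bond C9–C10. The hindered alkylation in ammonia competes with reduction of the benzylic bromide.
- Comparison: the chosen plan makes C10 by catalysis on a commercial enone and does not have to obtain A2 as a single enantiomer.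

**Alternative 2:** The cut is through the arene (C1'–C6' and C2'–C3'). The siloxyalkyne A5, which already contains the complete drimane unit, would be heated with cyclobutenone A6 (Danheiser benzannulation). A6 opens to a vinylketene that adds across the alkyne, and electrocyclic opening and closure give phenol A4. Oxidation with (KSO3)2NO and fluoride treatment would finish the synthesis.
- Merits: A4 has a free hydroxyl on C6' and a silyl ether on C2', so the endgame is about two steps instead of four and needs neither demethylation nor hydrolysis. In this respect it is better than the chosen plan.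
- Weak points: the whole terpene half with its three stereocentres and exocyclic alkene must exist before the key step, so the stereochemical problem is postponed to the synthesis of A5 (chiral pool degradation and ynol ether homologation). A6 needs its own synthesis. Ketene intermediates are heated in the presence of the alkene.
- Comparison: the chosen plan builds the terpene half from three simple components with catalytic control. It accepts a longer endgame in exchange.

**Alternative 3:** The cuts are C4–C5 and C9–C10. Cp2TiCl (trivalent titanium, from Cp2TiCl2 and Mn) would open the epoxide of the acyclic epoxytriene A7 to a C4 radical. This closes ring A and ring B and ends by loss of hydrogen from the C8 methyl group, giving the 3-hydroxy decalin A8. Deoxygenation at C3 (Barton–McCombie, two steps) would give 19.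
- Merits: both rings, the exocyclic alkene and C5, C9 and C10 are formed in one step from a precursor made by allylating aryllithium 6 and epoxidising. The route to 19 would be several steps shorter than the chosen one.
- Weak points: the C3 hydroxyl is not in the target and costs two steps. Enantiopurity depends on a regio- and enantioselective terminal epoxidation of a triene. The radical cascade is prone to early termination and to alkene isomers that are hard to separate.
- Comparison: the chosen plan is longer, but each ring and stereocentre is formed in a separate, correctable step and no oxygen has to be removed.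

Key step: step 6

## Route

Assumption: L* is the enantiomer of 1-(1-hydroxy-4-methylpentan-2-yl)-3-(2,4,6-trimethylphenyl)-4,5-dihydroimidazolium hexafluorophosphate that directs the alkyl group to the enone face giving the C10 configuration drawn; both enantiomers are available from leucinol.

Assumption: the trans ring fusion in 17 and the equatorial C11 in 18 are taken to be the thermodynamically preferred arrangements, as in drimanes generally.

Step 1
Reactants: 1 5-bromo-2-methylpent-2-ene
Product: 2 1-bromo-4-methoxy-4-methylpentane
Conditions: MeOH (solvent), H2SO4 (cat.), 50 °C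
Reagents that add atoms: methanol, CO
Why: Acid-catalysed Markovnikov hydroalkoxylation: protonation of the trisubstituted alkene gives the tertiary cation, which methanol captures; the primary bromide does not solvolyse at this temperature and unreacted alkene can be recycled.

Step 2
Reactants: 2 1-bromo-4-methoxy-4-methylpentane
Product: 3 (4-methoxy-4-methylpentyl)magnesium bromide
Conditions: Mg turnings, Et2O, 35 °C
Reagents that add atoms: magnesium, [Mg]
Why: Grignard formation by insertion of magnesium into the primary C–Br bond; the tertiary ether is inert and the titrated ethereal solution is used directly.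

Step 3
Reactants: 4 3,5-dimethoxybenzyl alcohol
Product: 5 tert-butyl[(3,5-dimethoxyphenyl)methoxy]dimethylsilane
Conditions: TBSCl, imidazole, DMF, 23 °C
Reagents that add atoms: tert-butyldimethylsilyl chloride, CC(C)(C)[Si](C)(C)Cl
Why: Standard silylation of a primary alcohol; the silyl ether masks the hydroxymethyl group through the organometallic and Lewis acid steps.

Step 4
Reactants: 5 tert-butyl[(3,5-dimethoxyphenyl)methoxy]dimethylsilane
Product: 8 [4-(tert-butyldimethylsilyloxymethyl)-2,6-dimethoxyphenyl]methanol, via aryllithium 6 (not isolated), via aldehyde 7 (not isolated)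
Conditions: n-BuLi, THF, 0 °C; DMF, 0 → 23 °C; then MeOH, NaBH4, 0 °C
Reagents that add atoms: N,N-dimethylformamide, CN(C)C=O
Why: Directed ortho-metalation: the ring position flanked by both methoxy groups (the future C1') is the most acidic and is lithiated selectively; formylation with DMF and borohydride reduction in the same flask install C11 as a hydroxymethyl group.

Step 5
Reactants: 8 [4-(tert-butyldimethylsilyloxymethyl)-2,6-dimethoxyphenyl]methanol
Product: 9 {[4-(bromomethyl)-3,5-dimethoxyphenyl]methoxy}(tert-butyl)dimethylsilane
Conditions: CBr4, PPh3, CH2Cl2, 0 °C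
Reagents that add atoms: tetrabromomethane, BrC(Br)(Br)Br
Why: Appel bromination under neutral conditions leaves the silyl ether intact; the electron-rich benzylic bromide ionises easily and is therefore used at once.

Step 6
Reactants: 10 3-methylcyclohex-2-en-1-one; 3 (4-methoxy-4-methylpentyl)magnesium bromide; 9 {[4-(bromomethyl)-3,5-dimethoxyphenyl]methoxy}(tert-butyl)dimethylsilane
Product: 12 (2R,3S)-2-{[4-(tert-butyldimethylsilyloxymethyl)-2,6-dimethoxyphenyl]methyl}-3-(4-methoxy-4-methylpentyl)-3-methylcyclohexan-1-one, via magnesium enolate 11 (not isolated)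
Conditions: Cu(OTf)2 (3 mol%), L* (4 mol%), Et2O, 0 °C; then 9, DMPU/THF, 0 → 23 °C
Reagents that add atoms: none
Why: The Grignard reagent deprotonates L* and reduces the copper salt to a monovalent copper complex of the chiral N-heterocyclic carbene; transmetalation, π-complexation of the enone, oxidative addition at the β carbon C10 (a trivalent copper intermediate) and reductive elimination form C1–C10 and leave the bromomagnesium enolate 11, whose double bond lies only between C8 and C9. DMPU then activates this enolate for SN2 displacement of bromide from the benzylic carbon of 9, which forms C9–C11. The closest known reaction type is the copper/carbene-catalysed asymmetric conjugate addition of Grignard reagents to 3-substituted cyclohexenones with alkylation of the magnesium enolate by allylic or benzylic halides. No ring is closed; ring B is the cyclohexenone itself. C10 is set by the chiral carbene ligand on copper, which selects the enone face. C9 is set by approach of the bromide anti to the larger C10 substituent (the chain), that is cis to the methyl group, and since C9 stays α to the C8 carbonyl both C9 epimers converge in step 11. The step needs 1,4- over 1,2-addition (secured by copper), C- over O-alkylation (secured by the covalent magnesium enolate and the soft benzylic bromide) and no coupling of 9 with residual Grignard reagent (secured by a slight excess of 10 over 3).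

Step 7
Reactants: 12 (2R,3S)-2-{[4-(tert-butyldimethylsilyloxymethyl)-2,6-dimethoxyphenyl]methyl}-3-(4-methoxy-4-methylpentyl)-3-methylcyclohexan-1-one
Product: 14 (5S,6R)-6-{[4-(tert-butyldimethylsilyloxymethyl)-2,6-dimethoxyphenyl]methyl}-5-(4-methoxy-4-methylpentyl)-5-methylcyclohex-2-en-1-one, via trimethylsilyl enol ether 13 (not isolated)
Conditions: LiN(i-Pr)2, THF, −78 °C; TMSCl; then Pd(OAc)2 (1.05 equiv), MeCN, 23 °C
Reagents that add atoms: none
Why: Saegusa oxidation: the amide base removes a proton from the unhindered C7 methylene and not from the tertiary C9, and divalent palladium converts the silyl enol ether into a palladium enolate that loses hydride from C6 to give the C6–C7 enone.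

Step 8
Reactants: 14 (5S,6R)-6-{[4-(tert-butyldimethylsilyloxymethyl)-2,6-dimethoxyphenyl]methyl}-5-(4-methoxy-4-methylpentyl)-5-methylcyclohex-2-en-1-one
Product: 15 tert-butyl{[(5S,6R)-6-{[4-(tert-butyldimethylsilyloxymethyl)-2,6-dimethoxyphenyl]methyl}-5-(4-methoxy-4-methylpentyl)-5-methylcyclohexa-1,3-dien-1-yl]oxy}dimethylsilane
Conditions: TBSOTf, Et3N, CH2Cl2, 0 → 23 °C
Reagents that add atoms: tert-butyldimethylsilyl trifluoromethanesulfonate, CC(C)(C)[Si](C)(C)OS(=O)(=O)C(F)(F)F
Why: Soft enolisation under equilibrating conditions: silylation of the carbonyl oxygen and loss of a proton from C5 give the linearly conjugated silyl dienol ether, whereas the cross-conjugated isomer would need a tetrasubstituted C8–C9 enol ether double bond with strong allylic strain.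

Step 9
Reactants: 15 tert-butyl{[(5S,6R)-6-{[4-(tert-butyldimethylsilyloxymethyl)-2,6-dimethoxyphenyl]methyl}-5-(4-methoxy-4-methylpentyl)-5-methylcyclohexa-1,3-dien-1-yl]oxy}dimethylsilane
Product: 16 (1R,4aR,8aS)-1-{[4-(tert-butyldimethylsilyloxymethyl)-2,6-dimethoxyphenyl]methyl}-5,5,8a-trimethyl-4a,5,6,7,8,8a-hexahydronaphthalen-2(1H)-one (cis-fused)
Conditions: TiCl4 (1.1 equiv), 2,6-di-tert-butylpyridine (0.2 equiv), CH2Cl2 (0.01 M), −78 °C
Reagents that add atoms: none
Why: TiCl4 ionises the tertiary methyl ether to the C4 cation, which is captured by the γ carbon C5 of the silyl dienol ether in an intramolecular vinylogous Mukaiyama-type tert-alkylation; only attack through C5 closes a six-membered ring (6-exo with respect to the C5–C6 double bond), and loss of the silyl group returns the C6–C7 enone. The tether on C10 reaches C5 most easily on its own face through a chair-like arrangement, so the cis ring fusion is expected as the kinetic outcome and C5 is left for correction in step 10.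

Step 10
Reactants: 16 (1R,4aR,8aS)-1-{[4-(tert-butyldimethylsilyloxymethyl)-2,6-dimethoxyphenyl]methyl}-5,5,8a-trimethyl-4a,5,6,7,8,8a-hexahydronaphthalen-2(1H)-one
Product: 17 (1R,4aS,8aS)-1-{[4-(tert-butyldimethylsilyloxymethyl)-2,6-dimethoxyphenyl]methyl}-5,5,8a-trimethyl-4a,5,6,7,8,8a-hexahydronaphthalen-2(1H)-one (trans-fused)
Conditions: KOt-Bu (0.3 equiv), t-BuOH/THF, 40 °C, argon
Reagents that add atoms: none
Why: Vinylogous epimerisation: reversible γ-deprotonation gives the extended dienolate, planar at C5, and reprotonation under thermodynamic control should accumulate the trans-fused enone, which avoids the extra gauche and syn-axial contacts of the cis isomer; C9, α to the carbonyl, equilibrates at the same time.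

Step 11
Reactants: 17 (1R,4aS,8aS)-1-{[4-(tert-butyldimethylsilyloxymethyl)-2,6-dimethoxyphenyl]methyl}-5,5,8a-trimethyl-4a,5,6,7,8,8a-hexahydronaphthalen-2(1H)-one
Product: 18 (1R,4aS,8aS)-1-{[4-(tert-butyldimethylsilyloxymethyl)-2,6-dimethoxyphenyl]methyl}-5,5,8a-trimethyloctahydronaphthalen-2(1H)-one
Conditions: H2 (1 atm), Pd/C, EtOAc, 23 °C; then NaOMe (cat.), MeOH, 23 °C
Reagents that add atoms: none
Why: Heterogeneous hydrogenation saturates the enone C6–C7 bond without creating a stereocentre, in a solvent in which the benzylic silyl ether is not hydrogenolysed; the brief methoxide treatment equilibrates C9 through the C8–C9 enolate so that C11 takes the equatorial position cis to the C10 methyl group.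

Step 12
Reactants: 18 (1R,4aS,8aS)-1-{[4-(tert-butyldimethylsilyloxymethyl)-2,6-dimethoxyphenyl]methyl}-5,5,8a-trimethyloctahydronaphthalen-2(1H)-one
Product: 19 tert-butyl[(3,5-dimethoxy-4-{[(1S,4aS,8aS)-5,5,8a-trimethyl-2-methylidenedecahydronaphthalen-1-yl]methyl}phenyl)methoxy]dimethylsilane
Conditions: Ph3PCH3Br, KOt-Bu, toluene, 90 °C
Reagents that add atoms: methyltriphenylphosphonium bromide, C[P+](c1ccccc1)(c1ccccc1)c1ccccc1.[Br-]
Why: Wittig methylenation with the unstabilised ylide at elevated temperature, as commonly applied to hindered 8-oxo drimanes and labdanes; once C8 is an alkene carbon, C9 can no longer epimerise.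

Step 13
Reactants: 19 tert-butyl[(3,5-dimethoxy-4-{[(1S,4aS,8aS)-5,5,8a-trimethyl-2-methylidenedecahydronaphthalen-1-yl]methyl}phenyl)methoxy]dimethylsilane
Product: 20 5-(tert-butyldimethylsilyloxymethyl)-3-methoxy-2-{[(1S,4aS,8aS)-5,5,8a-trimethyl-2-methylidenedecahydronaphthalen-1-yl]methyl}phenol
Conditions: NaSEt, DMF, 120 °C; aq. NH4Cl work-up
Reagents that add atoms: none
Why: Nucleophilic (SN2) demethylation of an aryl methyl ether by thiolate; the phenoxide formed deactivates the second, equivalent methoxy group so that only one is removed, and the non-acidic medium preserves the exocyclic alkene.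

Step 14
Reactants: 20 5-(tert-butyldimethylsilyloxymethyl)-3-methoxy-2-{[(1S,4aS,8aS)-5,5,8a-trimethyl-2-methylidenedecahydronaphthalen-1-yl]methyl}phenol
Product: 21 5-(tert-butyldimethylsilyloxymethyl)-3-methoxy-2-{[(1S,4aS,8aS)-5,5,8a-trimethyl-2-methylidenedecahydronaphthalen-1-yl]methyl}cyclohexa-2,5-diene-1,4-dione
Conditions: (KSO3)2NO, KH2PO4, acetone/H2O, 23 °C
Reagents that add atoms: potassium nitrosodisulfonate (KSO3)2NO, [K+].[K+].[O-]S(=O)(=O)N([O])S(=O)(=O)[O-]
Why: Teuber oxidation: the nitroxyl radical converts a phenol with a free para position (C3') into the para-quinone, the new oxygen coming from the reagent; alkene and silyl ether are inert.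

Step 15
Reactants: 21 5-(tert-butyldimethylsilyloxymethyl)-3-methoxy-2-{[(1S,4aS,8aS)-5,5,8a-trimethyl-2-methylidenedecahydronaphthalen-1-yl]methyl}cyclohexa-2,5-diene-1,4-dione
Product: 22 5-(tert-butyldimethylsilyloxymethyl)-3-hydroxy-2-{[(1S,4aS,8aS)-5,5,8a-trimethyl-2-methylidenedecahydronaphthalen-1-yl]methyl}cyclohexa-2,5-diene-1,4-dione
Conditions: NaOH (1 M aq.), MeOH/THF, 0 °C; then dilute HCl to pH 3, 0 °C
Reagents that add atoms: sodium hydroxide, [Na+].[OH-]
Why: Hydrolysis of a vinylogous ester by addition of hydroxide to the methoxy-bearing quinone carbon and loss of methoxide; the product is a vinylogous carboxylate that resists further attack, and cold dilute acid liberates the hydroxyquinone without touching the alkene.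

Step 16
Reactants: 22 5-(tert-butyldimethylsilyloxymethyl)-3-hydroxy-2-{[(1S,4aS,8aS)-5,5,8a-trimethyl-2-methylidenedecahydronaphthalen-1-yl]methyl}cyclohexa-2,5-diene-1,4-dione
Product: 23 tauranin, 3-hydroxy-5-(hydroxymethyl)-2-{[(1S,4aS,8aS)-5,5,8a-trimethyl-2-methylidenedecahydronaphthalen-1-yl]methyl}cyclohexa-2,5-diene-1,4-dione
Conditions: Bu4NF, AcOH (1:1), THF, 23 °C
Reagents that add atoms: none
Why: Fluoride-mediated cleavage of the primary silyl ether, buffered with acetic acid so that neither the acid-labile exocyclic alkene nor the base-sensitive hydroxymethyl quinone meets strong acid or base.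

## Compound list

1 | 5-bromo-2-methylpent-2-ene | CC(C)=CCCBr | starting material
2 | 1-bromo-4-methoxy-4-methylpentane | COC(C)(C)CCCBr | intermediate
3 | (4-methoxy-4-methylpentyl)magnesium bromide | COC(C)(C)CCC[Mg]Br | intermediate
4 | 3,5-dimethoxybenzyl alcohol | COc1cc(CO)cc(OC)c1 | starting material
5 | tert-butyl[(3,5-dimethoxyphenyl)methoxy]dimethylsilane | COc1cc(CO[Si](C)(C)C(C)(C)C)cc(OC)c1 | intermediate
6 | [4-(tert-butyldimethylsilyloxymethyl)-2,6-dimethoxyphenyl]lithium | [Li]c1c(OC)cc(CO[Si](C)(C)C(C)(C)C)cc1OC | intermediate (not isolated)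
7 | 4-(tert-butyldimethylsilyloxymethyl)-2,6-dimethoxybenzaldehyde | O=Cc1c(OC)cc(CO[Si](C)(C)C(C)(C)C)cc1OC | intermediate (not isolated)
8 | [4-(tert-butyldimethylsilyloxymethyl)-2,6-dimethoxyphenyl]methanol | OCc1c(OC)cc(CO[Si](C)(C)C(C)(C)C)cc1OC | intermediate
9 | {[4-(bromomethyl)-3,5-dimethoxyphenyl]methoxy}(tert-butyl)dimethylsilane | BrCc1c(OC)cc(CO[Si](C)(C)C(C)(C)C)cc1OC | intermediate
10 | 3-methylcyclohex-2-en-1-one | CC1=CC(=O)CCC1 | starting material
11 | bromomagnesium (3S)-3-(4-methoxy-4-methylpentyl)-3-methylcyclohex-1-en-1-olate | Br[Mg]OC1=C[C@@](C)(CCCC(C)(C)OC)CCC1 | intermediate (not isolated)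
12 | (2R,3S)-2-{[4-(tert-butyldimethylsilyloxymethyl)-2,6-dimethoxyphenyl]methyl}-3-(4-methoxy-4-methylpentyl)-3-methylcyclohexan-1-one | O=C1CCC[C@](C)(CCCC(C)(C)OC)[C@H]1Cc1c(OC)cc(CO[Si](C)(C)C(C)(C)C)cc1OC | intermediate
13 | {[(5S,6R)-6-{[4-(tert-butyldimethylsilyloxymethyl)-2,6-dimethoxyphenyl]methyl}-5-(4-methoxy-4-methylpentyl)-5-methylcyclohex-1-en-1-yl]oxy}trimethylsilane | C[Si](C)(C)OC1=CCC[C@](C)(CCCC(C)(C)OC)[C@H]1Cc1c(OC)cc(CO[Si](C)(C)C(C)(C)C)cc1OC | intermediate (not isolated)
14 | (5S,6R)-6-{[4-(tert-butyldimethylsilyloxymethyl)-2,6-dimethoxyphenyl]methyl}-5-(4-methoxy-4-methylpentyl)-5-methylcyclohex-2-en-1-one | O=C1C=CC[C@](C)(CCCC(C)(C)OC)[C@H]1Cc1c(OC)cc(CO[Si](C)(C)C(C)(C)C)cc1OC | intermediate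
15 | tert-butyl{[(5S,6R)-6-{[4-(tert-butyldimethylsilyloxymethyl)-2,6-dimethoxyphenyl]methyl}-5-(4-methoxy-4-methylpentyl)-5-methylcyclohexa-1,3-dien-1-yl]oxy}dimethylsilane | CC(C)(C)[Si](C)(C)OC1=CC=C[C@](C)(CCCC(C)(C)OC)[C@H]1Cc1c(OC)cc(CO[Si](C)(C)C(C)(C)C)cc1OC | intermediate
16 | (1R,4aR,8aS)-1-{[4-(tert-butyldimethylsilyloxymethyl)-2,6-dimethoxyphenyl]methyl}-5,5,8a-trimethyl-4a,5,6,7,8,8a-hexahydronaphthalen-2(1H)-one (cis-fused) | O=C1C=C[C@@H]2C(C)(C)CCC[C@]2(C)[C@H]1Cc1c(OC)cc(CO[Si](C)(C)C(C)(C)C)cc1OC | intermediate
17 | (1R,4aS,8aS)-1-{[4-(tert-butyldimethylsilyloxymethyl)-2,6-dimethoxyphenyl]methyl}-5,5,8a-trimethyl-4a,5,6,7,8,8a-hexahydronaphthalen-2(1H)-one (trans-fused) | O=C1C=C[C@H]2C(C)(C)CCC[C@]2(C)[C@H]1Cc1c(OC)cc(CO[Si](C)(C)C(C)(C)C)cc1OC | intermediate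
18 | (1R,4aS,8aS)-1-{[4-(tert-butyldimethylsilyloxymethyl)-2,6-dimethoxyphenyl]methyl}-5,5,8a-trimethyloctahydronaphthalen-2(1H)-one | O=C1CC[C@H]2C(C)(C)CCC[C@]2(C)[C@H]1Cc1c(OC)cc(CO[Si](C)(C)C(C)(C)C)cc1OC | intermediate
19 | tert-butyl[(3,5-dimethoxy-4-{[(1S,4aS,8aS)-5,5,8a-trimethyl-2-methylidenedecahydronaphthalen-1-yl]methyl}phenyl)methoxy]dimethylsilane | C=C1CC[C@H]2C(C)(C)CCC[C@]2(C)[C@H]1Cc1c(OC)cc(CO[Si](C)(C)C(C)(C)C)cc1OC | intermediate
20 | 5-(tert-butyldimethylsilyloxymethyl)-3-methoxy-2-{[(1S,4aS,8aS)-5,5,8a-trimethyl-2-methylidenedecahydronaphthalen-1-yl]methyl}phenol | C=C1CC[C@H]2C(C)(C)CCC[C@]2(C)[C@H]1Cc1c(O)cc(CO[Si](C)(C)C(C)(C)C)cc1OC | intermediate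
21 | 5-(tert-butyldimethylsilyloxymethyl)-3-methoxy-2-{[(1S,4aS,8aS)-5,5,8a-trimethyl-2-methylidenedecahydronaphthalen-1-yl]methyl}cyclohexa-2,5-diene-1,4-dione | C=C1CC[C@H]2C(C)(C)CCC[C@]2(C)[C@H]1CC1=C(OC)C(=O)C(CO[Si](C)(C)C(C)(C)C)=CC1=O | intermediate
22 | 5-(tert-butyldimethylsilyloxymethyl)-3-hydroxy-2-{[(1S,4aS,8aS)-5,5,8a-trimethyl-2-methylidenedecahydronaphthalen-1-yl]methyl}cyclohexa-2,5-diene-1,4-dione | C=C1CC[C@H]2C(C)(C)CCC[C@]2(C)[C@H]1CC1=C(O)C(=O)C(CO[Si](C)(C)C(C)(C)C)=CC1=O | intermediate
23 | tauranin, 3-hydroxy-5-(hydroxymethyl)-2-{[(1S,4aS,8aS)-5,5,8a-trimethyl-2-methylidenedecahydronaphthalen-1-yl]methyl}cyclohexa-2,5-diene-1,4-dione | C=C1CC[C@H]2C(C)(C)CCC[C@]2(C)[C@H]1CC1=C(O)C(=O)C(CO)=CC1=O | target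

## Step count and risks

Total step count: 16. Longest linear sequence: 14 steps (steps 3–16, from 4); the Grignard branch (steps 1–2) joins at step 6.

Least certain steps:

**Step 6 (key step).** The most likely failure is sluggish C-alkylation of the hindered magnesium enolate beside the new quaternary centre. This would lead to protonation on work-up, O-alkylation, or copper-mediated coupling of the bromide with residual Grignard reagent. Insufficient enantioface selection by the carbene ligand for this functionalised chain is the second concern. Fallback: starting from 10 and 3, the conjugate addition is run as before but quenched with TMSCl, and the trimethylsilyl enol ether F1 is isolated. MeLi in THF then releases the lithium enolate regiospecifically, which is alkylated with 9 in THF/DMPU. This returns to the route at 12.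

**Step 9.** Likely failures are loss of the tertiary cation by elimination and protodesilylation of the dienol ether before the C4–C5 bond forms. Incomplete regiocontrol in step 8 would add to this. Fallback: starting from 14, the thermodynamic potassium dienolate (KOt-Bu, THF) is O-acetylated with Ac2O to the dienyl acetate F2. This nucleophile is more robust and tolerates a stronger Lewis acid (SnCl4, CH2Cl2, −40 → 0 °C) for ionisation of the ether and ring closure. The fallback returns at 16 and bypasses 15.

**Step 10.** The γ-deprotonation at the hindered C5–H may be slow, or the thermodynamic bias toward the trans fusion may be too small, leaving the ring-fusion epimerisation incomplete. Fallback: starting from 16, the potassium dienolate is protonated kinetically at C7 (KOt-Bu, THF, then AcOH at −78 °C) to give the deconjugated β,γ-unsaturated ketone F3. Hydrogen atom transfer hydrogenation of its C5–C6 alkene (Mn(dpm)3, dpm = 2,2,6,6-tetramethylheptane-3,5-dionate, with PhSiH3 and t-BuOOH in i-PrOH) goes through a tertiary C5 radical that accepts hydrogen to give the more stable trans-decalin. After the methoxide equilibration of step 11 this returns at 18.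

**Step 12.** Addition of the ylide to the C8 carbonyl, flanked by the substituted C9, may be slow. Enolisation with loss of configuration at C9 would then compete. Fallback: starting from 18, Me3SiCH2Li with CeCl3 (THF, −78 °C) adds to the ketone to give the β-hydroxysilane F4. Syn-elimination with KH in THF (Peterson olefination) gives the alkene and returns at 19.

**Step 15.** Hydroxide or methoxide may add at the unsubstituted quinone position, or base may degrade the quinone, instead of clean substitution of the methoxy group. Fallback: starting from 20, the second methyl ether is removed with excess NaSEt in DMF at 150 °C to give the resorcinol F5. Oxidation with (KSO3)2NO, which converts 2,5-disubstituted resorcinols into 2-hydroxy-1,4-benzoquinones, then gives the hydroxyquinone directly. This returns at 22 and bypasses 21.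

## Further compounds

F1 | step 6 | trimethyl{[(3S)-3-(4-methoxy-4-methylpentyl)-3-methylcyclohex-1-en-1-yl]oxy}silane | C[Si](C)(C)OC1=C[C@@](C)(CCCC(C)(C)OC)CCC1
F2 | step 9 | (5S,6R)-6-{[4-(tert-butyldimethylsilyloxymethyl)-2,6-dimethoxyphenyl]methyl}-5-(4-methoxy-4-methylpentyl)-5-methylcyclohexa-1,3-dien-1-yl acetate | CC(=O)OC1=CC=C[C@](C)(CCCC(C)(C)OC)[C@H]1Cc1c(OC)cc(CO[Si](C)(C)C(C)(C)C)cc1OC
F3 | step 10 | (1R,8aR)-1-{[4-(tert-butyldimethylsilyloxymethyl)-2,6-dimethoxyphenyl]methyl}-5,5,8a-trimethyl-1,5,6,7,8,8a-hexahydronaphthalen-2(3H)-one | O=C1CC=C2C(C)(C)CCC[C@]2(C)[C@H]1Cc1c(OC)cc(CO[Si](C)(C)C(C)(C)C)cc1OC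
F4 | step 12 | (1R,2S,4aS,8aS)-1-{[4-(tert-butyldimethylsilyloxymethyl)-2,6-dimethoxyphenyl]methyl}-5,5,8a-trimethyl-2-[(trimethylsilyl)methyl]decahydronaphthalen-2-ol (axial hydroxyl expected) | C[Si](C)(C)C[C@]1(O)CC[C@H]2C(C)(C)CCC[C@]2(C)[C@H]1Cc1c(OC)cc(CO[Si](C)(C)C(C)(C)C)cc1OC
F5 | step 15 | 5-(tert-butyldimethylsilyloxymethyl)-2-{[(1S,4aS,8aS)-5,5,8a-trimethyl-2-methylidenedecahydronaphthalen-1-yl]methyl}benzene-1,3-diol | C=C1CC[C@H]2C(C)(C)CCC[C@]2(C)[C@H]1Cc1c(O)cc(CO[Si](C)(C)C(C)(C)C)cc1O
A1 | alternative 1 | cyclopropane-fused carbinol, C15 bridging C9 and C10 on the face of the C8 hydroxyl, 4,4-dimethyl, H5 on the opposite face | O[C@H]1CC[C@H]2C(C)(C)CCC[C@@]23C[C@@H]13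
A2 | alternative 1 | 5,5-dimethyl-2,3,4,4a,5,6,7,8-octahydronaphthalen-2-ol (C9–C10 alkene, C8 hydroxyl anti to H5) | O[C@H]1CC[C@H]2C(C)(C)CCCC2=C1
A3 | alternative 1 | cyclopropyl ketone from oxidation of A1 at C8 | O=C1CC[C@H]2C(C)(C)CCC[C@@]23C[C@@H]13
A4 | alternative 2 | 5-(tert-butyldimethylsilyloxymethyl)-3-(triisopropylsilyloxy)-2-{[(1S,4aS,8aS)-5,5,8a-trimethyl-2-methylidenedecahydronaphthalen-1-yl]methyl}phenol | C=C1CC[C@H]2C(C)(C)CCC[C@]2(C)[C@H]1Cc1c(O[Si](C(C)C)(C(C)C)C(C)C)cc(CO[Si](C)(C)C(C)(C)C)cc1O
A5 | alternative 2 | triisopropyl({3-[(1S,4aS,8aS)-5,5,8a-trimethyl-2-methylidenedecahydronaphthalen-1-yl]prop-1-yn-1-yl}oxy)silane | C=C1CC[C@H]2C(C)(C)CCC[C@]2(C)[C@H]1CC#CO[Si](C(C)C)(C(C)C)C(C)C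
A6 | alternative 2 | 3-(tert-butyldimethylsilyloxymethyl)cyclobut-2-en-1-one | O=C1C=C(CO[Si](C)(C)C(C)(C)C)C1
A7 | alternative 3 | tert-butyl[(4-{(2E,6E)-9-[(2S)-3,3-dimethyloxiran-2-yl]-3,7-dimethylnona-2,6-dien-1-yl}-3,5-dimethoxyphenyl)methoxy]dimethylsilane | CC1(C)O[C@H]1CC/C(C)=C/CC/C(C)=C/Cc1c(OC)cc(CO[Si](C)(C)C(C)(C)C)cc1OC
A8 | alternative 3 | (2S,4aR,5S,8aR)-5-{[4-(tert-butyldimethylsilyloxymethyl)-2,6-dimethoxyphenyl]methyl}-1,1,4a-trimethyl-6-methylidenedecahydronaphthalen-2-ol (3β-hydroxy trans-decalin) | C=C1CC[C@H]2C(C)(C)[C@@H](O)CC[C@]2(C)[C@H]1Cc1c(OC)cc(CO[Si](C)(C)C(C)(C)C)cc1OC
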